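The 2,2-dimethyl-2H-pyran ring (chromene numbering) is disconnected at O1–C2 and C3=C4, which exposes a salicylaldehyde and an isobutenyl unit. The key step joins the symmetric 2,6-dihydroxy-4-silyloxybenzaldehyde 3, (2-methylprop-1-enyl)boronic acid and catalytic dibenzylamine in a Petasis condensation; loss of the amine gives a vinyl o-quinone methide whose oxa-6π electrocyclization closes the pyran ring. It exploits the fact that C4 is a benzylic carbon ortho to the pyran oxygen O1, and that the two hydroxyls flanking the formyl group are equivalent: one becomes O1, the other (C5–OH) then directs the prenyl group to C6 by Claisen rearrangement and finally serves, as its triflate, to attach the benzofuran.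

Key step: step 2

Remark on the chemistry: the target has no stereocentre and no stereogenic double bond (the prenyl alkene carries two methyl groups, the C3=C4 alkene is cis by ring constraint). It is therefore achiral, and no enantio- or diastereocontrol is needed. Chromene numbering (O1, C2, C3, C4, C4a, C5–C8, C8a) is used throughout.

Step 1
Reactants: 1 2,4,6-trihydroxybenzaldehyde; 2 chlorotriisopropylsilane
Product: 3 2,6-dihydroxy-4-[(triisopropylsilyl)oxy]benzaldehyde
Conditions: TIPSCl (1.05 equiv), imidazole (2.2 equiv), DMF, 0 °C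
Reagents that add atoms: chlorotriisopropylsilane 2, CC(C)[Si](Cl)(C(C)C)C(C)C
Why: Selective phenol silylation; the 4-OH is the most acidic hydroxyl and the only one neither flanked by nor hydrogen-bonded to the formyl group, so the bulky silyl chloride should take it in preference to the 2- and 6-OH.

Step 2
Reactants: 3 2,6-dihydroxy-4-[(triisopropylsilyl)oxy]benzaldehyde; 4 (2-methylprop-1-en-1-yl)boronic acid
Product: 7 2,2-dimethyl-7-[(triisopropylsilyl)oxy]-2H-chromen-5-ol, via 2-[1-(dibenzylamino)-3-methylbut-2-en-1-yl]-5-[(triisopropylsilyl)oxy]benzene-1,3-diol 5 (not isolated), via 3-hydroxy-2-(3-methylbut-2-en-1-ylidene)-5-[(triisopropylsilyl)oxy]cyclohexa-3,5-dien-1-one 6 (not isolated)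
Conditions: 4 (1.5 equiv), Bn2NH (0.4 equiv), 4 Å MS, 1,4-dioxane, 90 °C
Reagents that add atoms: (2-methylprop-1-en-1-yl)boronic acid 4, CC(C)=CB(O)O
Why: Dibenzylamine condenses with the formyl group of 3 to an iminium ion held beside the boronate that 4 forms on an ortho phenol oxygen, and the 2-methylpropenyl group migrates from boron to the benzylic carbon (Petasis borono-Mannich reaction), which makes the C4–C3 bond in amine 5. At 90 °C the electron-rich ring of 5 expels dibenzylamine, which re-enters the cycle, to give the vinyl o-quinone methide 6, and 6 closes by a thermal disrotatory oxa-6π electrocyclization that makes the O1–C2 bond and leaves the alkene at C3=C4. The closest known reaction type is the amine-catalysed condensation of salicylaldehydes with alkenylboronic acids to 2H-chromenes. The one ring closed is the pyran ring, by 6π electrocyclization of a 1-oxatriene and not by an ionic attack of the phenol. No stereocentre arises because C2 carries two methyl groups, and the C3=C4 alkene is cis by ring constraint. The selectivity needed is the choice of the oxygen that closes: the two ortho hydroxyls of 3 are equivalent, so either closure gives 7 and either geometry of the exocyclic alkene of 6 has an oxygen s-cis to the diene, while the para oxygen is blocked as its TIPS ether.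

Step 3
Reactants: 8 2-methylbut-3-en-2-ol; 9 isobutyl chloroformate
Product: 11 isobutyl (2-methylbut-3-en-2-yl) carbonate, via lithium 2-methylbut-3-en-2-olate 10 (not isolated)
Conditions: n-BuLi (1.0 equiv), THF, −78 °C; then ClCO2i-Bu, −78 °C to rt
Reagents that add atoms: isobutyl chloroformate 9, CC(C)COC(=O)Cl
Why: Acylation of the lithium alkoxide of a tertiary allylic alcohol with a chloroformate is a standard carbonate synthesis.

Step 4
Reactants: 7 2,2-dimethyl-7-[(triisopropylsilyl)oxy]-2H-chromen-5-ol; 11 isobutyl (2-methylbut-3-en-2-yl) carbonate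
Product: 12 triisopropyl({2,2-dimethyl-5-[(2-methylbut-3-en-2-yl)oxy]-2H-chromen-7-yl}oxy)silane
Conditions: Pd(PPh3)4 (3 mol %), THF, 0 °C to rt
Reagents that add atoms: none
Why: Tsuji–Trost O-allylation (reverse prenylation): Pd(0) ionizes the carbonate with loss of CO2, the isobutoxide deprotonates the C5 phenol, and the phenoxide should attack the more substituted terminus of the π-(1,1-dimethylallyl)palladium cation under kinetic control at low temperature.

Step 5
Reactants: 12 triisopropyl({2,2-dimethyl-5-[(2-methylbut-3-en-2-yl)oxy]-2H-chromen-7-yl}oxy)silane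
Product: 14 2,2-dimethyl-6-(3-methylbut-2-en-1-yl)-7-[(triisopropylsilyl)oxy]-2H-chromen-5-ol, via 2,2-dimethyl-6-(3-methylbut-2-en-1-yl)-7-[(triisopropylsilyl)oxy]-2H-chromen-5(6H)-one 13 (not isolated)
Conditions: PhMe, 110–120 °C (sealed tube)
Reagents that add atoms: none
Why: Aromatic Claisen rearrangement ([3,3]): C6 is the only unsubstituted ortho carbon of the C5 oxygen, the allylic inversion turns the 1,1-dimethylallyl group into a prenyl group, and tautomerization of dienone 13 restores the phenol.

Step 6
Reactants: 14 2,2-dimethyl-6-(3-methylbut-2-en-1-yl)-7-[(triisopropylsilyl)oxy]-2H-chromen-5-ol; 15 trifluoromethanesulfonic anhydride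
Product: 16 2,2-dimethyl-6-(3-methylbut-2-en-1-yl)-7-[(triisopropylsilyl)oxy]-2H-chromen-5-yl trifluoromethanesulfonate
Conditions: Tf2O (1.2 equiv), pyridine, CH2Cl2, −20 to 0 °C
Reagents that add atoms: trifluoromethanesulfonic anhydride 15, O=S(=O)(OS(=O)(=O)C(F)(F)F)C(F)(F)F
Why: Standard triflation of a phenol; pyridine buffers the triflic acid so that the prenyl and chromene alkenes are not protonated.

Step 7
Reactants: 17 benzofuran-6-ol; 2 chlorotriisopropylsilane
Product: 18 (benzofuran-6-yloxy)triisopropylsilane
Conditions: TIPSCl (1.1 equiv), imidazole (2.2 equiv), DMF, rt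
Reagents that add atoms: chlorotriisopropylsilane 2, CC(C)[Si](Cl)(C(C)C)C(C)C
Why: Standard silylation of a phenol; the silyl ether masks the acidic OH for the lithiation that follows.

Step 8
Reactants: 16 2,2-dimethyl-6-(3-methylbut-2-en-1-yl)-7-[(triisopropylsilyl)oxy]-2H-chromen-5-yl trifluoromethanesulfonate; 18 (benzofuran-6-yloxy)triisopropylsilane
Product: 21 triisopropyl[(2-{2,2-dimethyl-6-(3-methylbut-2-en-1-yl)-7-[(triisopropylsilyl)oxy]-2H-chromen-5-yl}benzofuran-6-yl)oxy]silane, via {6-[(triisopropylsilyl)oxy]benzofuran-2-yl}lithium 19 (not isolated), via chloro{6-[(triisopropylsilyl)oxy]benzofuran-2-yl}zinc 20 (not isolated)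
Conditions: 18 (1.3 equiv), n-BuLi (1.25 equiv), THF, −78 °C; ZnCl2 (1.4 equiv), −78 °C to rt; then 16, Pd2(dba)3 (2.5 mol %), XPhos (10 mol %), THF, 60 °C
Reagents that add atoms: none
Why: Negishi coupling: benzofuran is lithiated at C2, its most acidic C–H (the bulky OTIPS group is a poor ortho director), the zinc reagent 20 is a stable 2-heteroaryl nucleophile, and a bulky biarylphosphine palladium catalyst should couple it with the di-ortho-substituted triflate, whose C5 is meta to both ring oxygens and so not deactivated toward oxidative addition.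

Step 9
Reactants: 21 triisopropyl[(2-{2,2-dimethyl-6-(3-methylbut-2-en-1-yl)-7-[(triisopropylsilyl)oxy]-2H-chromen-5-yl}benzofuran-6-yl)oxy]silane
Product: 22 cathafuran C, 5-(6-hydroxybenzofuran-2-yl)-2,2-dimethyl-6-(3-methylbut-2-en-1-yl)-2H-chromen-7-ol
Conditions: TBAF (2.4 equiv), AcOH (2.4 equiv), THF, 0 °C to rt
Reagents that add atoms: none
Why: Fluoride cleaves both aryl Si–O bonds (desilylation); acetic acid protonates the phenoxides as they form, so the prenyl group and the chromene meet neither strong base nor strong acid.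

Compound list
1 | 2,4,6-trihydroxybenzaldehyde | O=Cc1c(O)cc(O)cc1O | starting material
2 | chlorotriisopropylsilane | CC(C)[Si](Cl)(C(C)C)C(C)C | starting material
3 | 2,6-dihydroxy-4-[(triisopropylsilyl)oxy]benzaldehyde | O=Cc1c(O)cc(O[Si](C(C)C)(C(C)C)C(C)C)cc1O | intermediate
4 | (2-methylprop-1-en-1-yl)boronic acid | CC(C)=CB(O)O | starting material
5 | 2-[1-(dibenzylamino)-3-methylbut-2-en-1-yl]-5-[(triisopropylsilyl)oxy]benzene-1,3-diol | CC(C)=CC(N(Cc1ccccc1)Cc1ccccc1)c1c(O)cc(O[Si](C(C)C)(C(C)C)C(C)C)cc1O | intermediate (not isolated)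
6 | 3-hydroxy-2-(3-methylbut-2-en-1-ylidene)-5-[(triisopropylsilyl)oxy]cyclohexa-3,5-dien-1-one | CC(C)=CC=C1C(=O)C=C(O[Si](C(C)C)(C(C)C)C(C)C)C=C1O | intermediate (not isolated)
7 | 2,2-dimethyl-7-[(triisopropylsilyl)oxy]-2H-chromen-5-ol | CC1(C)C=Cc2c(O)cc(O[Si](C(C)C)(C(C)C)C(C)C)cc2O1 | intermediate
8 | 2-methylbut-3-en-2-ol | C=CC(C)(C)O | starting material
9 | isobutyl chloroformate | CC(C)COC(=O)Cl | starting material
10 | lithium 2-methylbut-3-en-2-olate | [Li+].[O-]C(C)(C)C=C | intermediate (not isolated)
11 | isobutyl (2-methylbut-3-en-2-yl) carbonate | C=CC(C)(C)OC(=O)OCC(C)C | intermediate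
12 | triisopropyl({2,2-dimethyl-5-[(2-methylbut-3-en-2-yl)oxy]-2H-chromen-7-yl}oxy)silane | C=CC(C)(C)Oc1cc(O[Si](C(C)C)(C(C)C)C(C)C)cc2c1C=CC(C)(C)O2 | intermediate
13 | 2,2-dimethyl-6-(3-methylbut-2-en-1-yl)-7-[(triisopropylsilyl)oxy]-2H-chromen-5(6H)-one (racemic at C6, transient) | O=C1C(CC=C(C)C)C(O[Si](C(C)C)(C(C)C)C(C)C)=CC2=C1C=CC(C)(C)O2 | intermediate (not isolated)
14 | 2,2-dimethyl-6-(3-methylbut-2-en-1-yl)-7-[(triisopropylsilyl)oxy]-2H-chromen-5-ol | CC(C)=CCc1c(O[Si](C(C)C)(C(C)C)C(C)C)cc2c(c1O)C=CC(C)(C)O2 | intermediate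
15 | trifluoromethanesulfonic anhydride | O=S(=O)(OS(=O)(=O)C(F)(F)F)C(F)(F)F | starting material
16 | 2,2-dimethyl-6-(3-methylbut-2-en-1-yl)-7-[(triisopropylsilyl)oxy]-2H-chromen-5-yl trifluoromethanesulfonate | CC(C)=CCc1c(O[Si](C(C)C)(C(C)C)C(C)C)cc2c(c1OS(=O)(=O)C(F)(F)F)C=CC(C)(C)O2 | intermediate
17 | benzofuran-6-ol | Oc1ccc2ccoc2c1 | starting material
18 | (benzofuran-6-yloxy)triisopropylsilane | CC(C)[Si](Oc1ccc2ccoc2c1)(C(C)C)C(C)C | intermediate
19 | {6-[(triisopropylsilyl)oxy]benzofuran-2-yl}lithium | [Li]c1cc2ccc(O[Si](C(C)C)(C(C)C)C(C)C)cc2o1 | intermediate (not isolated)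
20 | chloro{6-[(triisopropylsilyl)oxy]benzofuran-2-yl}zinc | Cl[Zn]c1cc2ccc(O[Si](C(C)C)(C(C)C)C(C)C)cc2o1 | intermediate (not isolated)
21 | triisopropyl[(2-{2,2-dimethyl-6-(3-methylbut-2-en-1-yl)-7-[(triisopropylsilyl)oxy]-2H-chromen-5-yl}benzofuran-6-yl)oxy]silane | CC(C)=CCc1c(O[Si](C(C)C)(C(C)C)C(C)C)cc2c(c1-c1cc3ccc(O[Si](C(C)C)(C(C)C)C(C)C)cc3o1)C=CC(C)(C)O2 | intermediate
22 | cathafuran C, 5-(6-hydroxybenzofuran-2-yl)-2,2-dimethyl-6-(3-methylbut-2-en-1-yl)-2H-chromen-7-ol (achiral) | CC(C)=CCc1c(O)cc2c(c1-c1cc3ccc(O)cc3o1)C=CC(C)(C)O2 | target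

Total step count: 9. Longest linear sequence: 7 steps (steps 1, 2, 4, 5, 6, 8, 9).

Steps most likely to fail

Step 2. The formyl group of 3 is electron-rich and hydrogen-bonded on both sides, so iminium formation may be slow. The alkenylboronic acid may then protodeboronate, and the o-quinone methide may be captured by a second phenol molecule instead of closing. The fallback sets out from 3 and comes back at 7, and makes the same two bonds in two operations with known chemistry. 3 is treated with an excess (about 3.5 equiv) of (2-methylprop-1-en-1-yl)magnesium bromide in THF at 0 °C to rt. Two equivalents are consumed by the phenols and the third adds to the formyl group. After NH4Cl work-up this should give 2-(1-hydroxy-3-methylbut-2-en-1-yl)-5-[(triisopropylsilyl)oxy]benzene-1,3-diol F1. Warming F1 in toluene at 60 °C with catalytic PPTS should dehydrate it to the o-quinone methide 6, which should close to 7.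

Step 8. Oxidative addition and transmetalation at the di-ortho-substituted C5 position may be sluggish, which leaves time for S–O cleavage of the triflate back to the phenol. Lithiation of 18 may also be incomplete or partly misdirected. The fallback sets out from 16 and comes back at 22; it builds the benzofuran on the chromene instead of coupling a preformed one. Sonogashira coupling of 16 with ethynyltrimethylsilane (Pd(PPh3)2Cl2, CuI, Et3N, DMF, 70 °C) should give triisopropyl({2,2-dimethyl-6-(3-methylbut-2-en-1-yl)-5-[(trimethylsilyl)ethynyl]-2H-chromen-7-yl}oxy)silane F2. Brief treatment with K2CO3 in MeOH at 0 °C should remove the alkynyl silyl group and give {[5-ethynyl-2,2-dimethyl-6-(3-methylbut-2-en-1-yl)-2H-chromen-7-yl]oxy}triisopropylsilane F3. A second Sonogashira coupling with 4-iodobenzene-1,3-diol under the same catalyst at 60–80 °C should be followed in the flask by 5-endo cyclization of the ortho hydroxyl onto the alkyne, to give 2-{2,2-dimethyl-6-(3-methylbut-2-en-1-yl)-7-[(triisopropylsilyl)oxy]-2H-chromen-5-yl}benzofuran-6-ol F4. TBAF/AcOH in THF should then give 22.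

Step 5. The tertiary allyl ether may fragment on heating (loss of isoprene back to 7). The neighbouring OTIPS group may slow the [3,3] shift, and the allyl group may drift to C8 by way of the C4a dienone. The fallback sets out from 7 and comes back at 14, and replaces steps 3–5. The sodium phenoxide of 7 (NaH, toluene, 0 °C) is treated with prenyl bromide at rt. In a non-polar solvent the contact ion pair should be C-alkylated at the ortho position, and C6 is the only free ortho carbon of the C5 oxygen. No new compound is made on this way (entry F0).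

Further compounds
F1 | step 2 | 2-(1-hydroxy-3-methylbut-2-en-1-yl)-5-[(triisopropylsilyl)oxy]benzene-1,3-diol | CC(C)=CC(O)c1c(O)cc(O[Si](C(C)C)(C(C)C)C(C)C)cc1O
F2 | step 8 | triisopropyl({2,2-dimethyl-6-(3-methylbut-2-en-1-yl)-5-[(trimethylsilyl)ethynyl]-2H-chromen-7-yl}oxy)silane | CC(C)=CCc1c(O[Si](C(C)C)(C(C)C)C(C)C)cc2c(c1C#C[Si](C)(C)C)C=CC(C)(C)O2
F3 | step 8 | {[5-ethynyl-2,2-dimethyl-6-(3-methylbut-2-en-1-yl)-2H-chromen-7-yl]oxy}triisopropylsilane | CC(C)=CCc1c(O[Si](C(C)C)(C(C)C)C(C)C)cc2c(c1C#C)C=CC(C)(C)O2
F4 | step 8 | 2-{2,2-dimethyl-6-(3-methylbut-2-en-1-yl)-7-[(triisopropylsilyl)oxy]-2H-chromen-5-yl}benzofuran-6-ol | CC(C)=CCc1c(O[Si](C(C)C)(C(C)C)C(C)C)cc2c(c1-c1cc3ccc(O)cc3o1)C=CC(C)(C)O2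
F0 | step 5 | none | none
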